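**Retrosynthetic overview**
1. Both exocyclic alkenes go in last, from a spiro[5.5]undec-7-ene-1,9-dione: Wittig bromomethylenation of the ring-B enone, then Petasis methylenation of the hindered ring-A ketone.
2. Ring B is closed by intramolecular aldol condensation of a 2-formyl-2-(3-oxobutyl)cyclohexanone. Its quaternary (spiro) carbon is made by intermolecular Michael addition of a cyclic β-keto ester to methyl vinyl ketone, trans to the C–Br bond.
3. Ring A, carrying the neopentylic secondary bromide, comes from an enantiospecific bromonium cyclisation of an acyclic bromochloro β-keto ester.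
4. That ester comes from the acetoacetate dianion and the triflate of (R)-2-bromo-3-chloro-3-methylbutan-1-ol, made by enantioselective bromochlorination of prenol.
5. Ring order: ring A first (step 4), ring B second (step 8).

Assumption: in step 1 the enantiomer of the chiral tridentate Schiff-base (salicylaldimine amino-alcohol) ligand that gives the (R)-bromochloro alcohol is used; every later stereochemical event is substrate-controlled. Spiro compounds are numbered with the ring-A carbonyl (later methylidene) carbon as C1, CHBr as C4, CMe2 as C5 and the spiro atom as C6.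

**Route**

Step 1
Reactants: 1 3-methylbut-2-en-1-ol (prenol)
Product: 2 (2R)-2-bromo-3-chloro-3-methylbutan-1-ol
Conditions: NBS, ClTi(OiPr)3, chiral tridentate Schiff-base ligand (20 mol %), hexanes, −20 °C
Reagents that add atoms: N-bromosuccinimide O=C1CCC(=O)N1Br; chlorotitanium triisopropoxide CC(C)O[Ti](Cl)(OC(C)C)OC(C)C
Why: Catalytic enantioselective bromochlorination of an allylic alcohol, in which the titanium-bound substrate receives Br+ on one alkene face inside the chiral ligand pocket and chloride adds anti at the tertiary (Markovnikov) carbon, so the only stereocentre (C2, R) is set by the ligand.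

Step 2
Reactants: 2 (2R)-2-bromo-3-chloro-3-methylbutan-1-ol
Product: 3 (2R)-2-bromo-3-chloro-3-methylbutyl trifluoromethanesulfonate
Conditions: Tf2O, 2,6-lutidine, CH2Cl2, −78 °C
Reagents that add atoms: trifluoromethanesulfonic anhydride O=S(=O)(OS(=O)(=O)C(F)(F)F)C(F)(F)F
Why: O-Sulfonylation (triflation) of the primary alcohol at low temperature leaves the C–Br stereocentre untouched, and the β-bromine slows ionisation enough for the crude triflate to be used directly.

Step 3
Reactants: 3 (2R)-2-bromo-3-chloro-3-methylbutyl trifluoromethanesulfonate; 4 methyl acetoacetate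
Product: 6 methyl (6R)-6-bromo-7-chloro-7-methyl-3-oxooctanoate, via methyl acetoacetate dianion 5 (not isolated)
Conditions: 4, NaH, THF, 0 °C; n-BuLi, 0 °C; then 3, −78 → −40 °C; AcOH quench at −40 °C
Reagents that add atoms: none
Why: Weiler dianion γ-alkylation (SN2 at the primary triflate, fast at −78 °C) builds the β-keto ester chain while the hindered secondary bromide is not touched and keeps its R configuration, the cold acidic quench preventing the product enolate from displacing bromide.

Step 4
Reactants: 6 methyl (6R)-6-bromo-7-chloro-7-methyl-3-oxooctanoate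
Product: 8 methyl (1R,3R)-3-bromo-2,2-dimethyl-6-oxocyclohexane-1-carboxylate, via bromonium chloride ion pair 7 (not isolated)
Conditions: (CF3)2CHOH, 23 °C
Reagents that add atoms: none
Why: Solvolytic enantiospecific bromonium-ion cyclisation, in which the tertiary chloride ionises with anchimeric help from bromine and the enol carbon of the β-keto ester attacks the tertiary carbon of the bromonium ion through a chair, so no bond to the CHBr carbon is broken and it stays R with Br equatorial (the ester-bearing carbon is epimerisable and is destroyed in step 5).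

Step 5
Reactants: 8 methyl (1R,3R)-3-bromo-2,2-dimethyl-6-oxocyclohexane-1-carboxylate; 9 but-3-en-2-one (methyl vinyl ketone)
Product: 10 methyl (1R,3R)-3-bromo-2,2-dimethyl-6-oxo-1-(3-oxobutyl)cyclohexane-1-carboxylate
Conditions: 9 (3 equiv), Cs2CO3 (20 mol %), MeCN, 0 → 23 °C
Reagents that add atoms: none
Why: Base-catalysed intermolecular Michael addition of the stabilised β-keto ester enolate to the unhindered enone creates the quaternary carbon next to CMe2, the enone adding by chair-like axial attack on the enolate face anti to the pseudo-axial C2 methyl and to the C3 bromine, so the oxobutyl chain ends trans and the ester cis to Br.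

Step 6
Reactants: 10 methyl (1R,3R)-3-bromo-2,2-dimethyl-6-oxo-1-(3-oxobutyl)cyclohexane-1-carboxylate
Product: 11 (2S,4R)-4-bromo-2-(3-hydroxybutyl)-2-(hydroxymethyl)-3,3-dimethylcyclohexan-1-ol (carbinol epimers)
Conditions: i-Bu2AlH (8 equiv), CH2Cl2, −78 → 23 °C; aq. potassium sodium tartrate
Reagents that add atoms: none
Why: Exhaustive hydride reduction of the ester and both ketones with an aluminium hydride that does not attack the hindered secondary alkyl bromide brings the ester carbon to the alcohol level, the new carbinol centres being irrelevant because they are re-oxidised.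

Step 7
Reactants: 11 (2S,4R)-4-bromo-2-(3-hydroxybutyl)-2-(hydroxymethyl)-3,3-dimethylcyclohexan-1-ol
Product: 12 (1S,3R)-3-bromo-2,2-dimethyl-6-oxo-1-(3-oxobutyl)cyclohexane-1-carbaldehyde
Conditions: (COCl)2, DMSO, CH2Cl2, −78 °C; Et3N, −78 → 0 °C
Reagents that add atoms: none
Why: Swern oxidation activates all three hydroxyls at −78 °C before the base is added, so the aldehyde and both ketones form without lactol-to-lactone over-oxidation, and the non-enolisable quaternary centre cannot epimerise.

Step 8
Reactants: 12 (1S,3R)-3-bromo-2,2-dimethyl-6-oxo-1-(3-oxobutyl)cyclohexane-1-carbaldehyde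
Product: 14 (4R,6R)-4-bromo-5,5-dimethylspiro[5.5]undec-7-ene-1,9-dione, via spiro ketol 13 (not isolated)
Conditions: p-TsOH·H2O (10 mol %), toluene, 80 °C, Dean–Stark
Reagents that add atoms: none
Why: Acid-catalysed intramolecular aldol condensation (the ring-closing half of a Robinson annulation) in which the methyl-ketone enol attacks the aldehyde, far more electrophilic than the hindered ring ketone, and the ketol dehydrates to the spiro cyclohexenone, acid being chosen over amine or hydroxide to avoid retro-Claisen loss of the formyl group.

Step 9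
Reactants: 14 (4R,6R)-4-bromo-5,5-dimethylspiro[5.5]undec-7-ene-1,9-dione
Product: 15 (4R,6R,9Z)-4-bromo-9-(bromomethylidene)-5,5-dimethylspiro[5.5]undec-7-en-1-one
Conditions: Ph3P+CH2Br Br−, NaN(SiMe3)2, THF, −78 → 0 °C; chromatography on AgNO3–SiO2
Reagents that add atoms: (bromomethyl)triphenylphosphonium bromide BrC[P+](c1ccccc1)(c1ccccc1)c1ccccc1.[Br-]
Why: Wittig bromomethylenation with the bulky ylide Ph3P=CHBr takes place at the enone carbonyl and not at the neopentyl-type ring-A ketone, and since no strong geometric bias is expected both double-bond isomers form and the Z isomer (Br syn to the ring CH=) is isolated by chromatography on silver-nitrate-impregnated silica.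

Step 10
Reactants: 15 (4R,6R,9Z)-4-bromo-9-(bromomethylidene)-5,5-dimethylspiro[5.5]undec-7-en-1-one
Product: 16 (4R,6S,9Z)-4-bromo-9-(bromomethylidene)-5,5-dimethyl-1-methylidenespiro[5.5]undec-7-ene
Conditions: Cp2TiMe2 (3 equiv), toluene/THF, 65 °C, dark
Reagents that add atoms: dimethyltitanocene Cp2TiMe2 C[Ti+2]C.c1cc[cH-]c1.c1cc[cH-]c1
Why: Petasis methylenation with the non-basic titanium methylidene converts the hindered, enolisable ketone next to the spiro carbon into the exocyclic methylene without eliminating the alkyl bromide or isomerising the bromodiene (the spiro descriptor changes from R to S only because the CIP priorities change).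

**Compound list**
1 | 3-methylbut-2-en-1-ol (prenol) | CC(C)=CCO | starting material
2 | (2R)-2-bromo-3-chloro-3-methylbutan-1-ol | OC[C@@H](Br)C(C)(C)Cl | intermediate
3 | (2R)-2-bromo-3-chloro-3-methylbutyl trifluoromethanesulfonate | O=S(=O)(OC[C@@H](Br)C(C)(C)Cl)C(F)(F)F | intermediate
4 | methyl acetoacetate (methyl 3-oxobutanoate) | COC(=O)CC(C)=O | starting material
5 | methyl acetoacetate dianion, sodium lithium salt (not isolated) | C=C([O-])C=C([O-])OC.[Na+].[Li+] | intermediate
6 | methyl (6R)-6-bromo-7-chloro-7-methyl-3-oxooctanoate | COC(=O)CC(=O)CC[C@@H](Br)C(C)(C)Cl | intermediate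
7 | bromonium chloride ion pair from 6 (not isolated) | COC(=O)CC(=O)CC[C@@H]1C(C)(C)[Br+]1.[Cl-] | intermediate
8 | methyl (1R,3R)-3-bromo-2,2-dimethyl-6-oxocyclohexane-1-carboxylate (Br and ester cis, both equatorial) | O=C1CC[C@@H](Br)C(C)(C)[C@H]1C(=O)OC | intermediate
9 | but-3-en-2-one (methyl vinyl ketone) | CC(=O)C=C | starting material
10 | methyl (1R,3R)-3-bromo-2,2-dimethyl-6-oxo-1-(3-oxobutyl)cyclohexane-1-carboxylate (chain trans to Br) | O=C1CC[C@@H](Br)C(C)(C)[C@@]1(CCC(C)=O)C(=O)OC | intermediate
11 | (2S,4R)-4-bromo-2-(3-hydroxybutyl)-2-(hydroxymethyl)-3,3-dimethylcyclohexan-1-ol (mixture at the two new carbinol carbons) | OC1CC[C@@H](Br)C(C)(C)[C@@]1(CCC(C)O)CO | intermediate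
12 | (1S,3R)-3-bromo-2,2-dimethyl-6-oxo-1-(3-oxobutyl)cyclohexane-1-carbaldehyde | O=C1CC[C@@H](Br)C(C)(C)[C@@]1(CCC(C)=O)C=O | intermediate
13 | (4R,6S)-4-bromo-7-hydroxy-5,5-dimethylspiro[5.5]undecane-1,9-dione (C7 epimers; not isolated) | O=C1CC[C@@H](Br)C(C)(C)[C@@]12C(O)CC(=O)CC2 | intermediate
14 | (4R,6R)-4-bromo-5,5-dimethylspiro[5.5]undec-7-ene-1,9-dione | O=C1CC[C@@H](Br)C(C)(C)[C@@]12C=CC(=O)CC2 | intermediate
15 | (4R,6R,9Z)-4-bromo-9-(bromomethylidene)-5,5-dimethylspiro[5.5]undec-7-en-1-one | O=C1CC[C@@H](Br)C(C)(C)[C@@]12C=C/C(=C\Br)CC2 | intermediate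
16 | (4R,6S,9Z)-4-bromo-9-(bromomethylidene)-5,5-dimethyl-1-methylidenespiro[5.5]undec-7-ene | C=C1CC[C@@H](Br)C(C)(C)[C@@]12C=C/C(=C\Br)CC2 | target

**Totals**
Total step count: 10. Longest linear sequence: 10 steps (from 1).

**Steps most likely to fail, with fallbacks**

Step 3. The strongly basic dianion may cause E2 or attack at bromine on the β-bromo triflate instead of SN2. The fallback sets out from 3 and avoids any strongly basic carbanion: copper-catalysed coupling with CH2=CHCH2MgBr (CuI cat., THF, −78 °C) gives (5R)-5-bromo-6-chloro-6-methylhept-1-ene F1. Ozonolysis (O3, CH2Cl2, −78 °C; PPh3) gives (4R)-4-bromo-5-chloro-5-methylhexanal F2. Roskamp homologation with methyl diazoacetate (SnCl2 cat., CH2Cl2, 23 °C) turns the aldehyde into the β-keto ester, and the sequence comes back to the route at 6.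

Step 5. The Michael addition creates two adjacent quaternary carbons and may be slow or reversible. The fallback sets out from 6 and inverts the order of the two C–C bond formations. The unhindered acyclic β-keto ester adds to 9 (K2CO3 cat., acetone, 0 °C) to give methyl (6R)-6-bromo-7-chloro-7-methyl-3-oxo-2-(3-oxobutyl)octanoate F3. The solvolytic bromonium cyclisation in (CF3)2CHOH then forms the congested quaternary carbon intramolecularly through a chair with Br and the ester equatorial and the chain axial. This gives the same diastereomer and comes back to the route at 10.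

Step 9. The Wittig reaction may give an unfavourable Z/E ratio, and the ylide may enolise the ketones. The fallback sets out from 14. Ramirez dibromo-olefination (CBr4, PPh3, toluene, 80 °C) gives (4R,6R)-4-bromo-9-(dibromomethylidene)-5,5-dimethylspiro[5.5]undec-7-en-1-one F4. Hydrogenolysis with Bu3SnH and catalytic Pd(PPh3)4 (toluene, 23 °C) then removes one vinylic bromine, zerovalent palladium inserting into the less encumbered C–Br bond. That bond is expected to be the one on the ring-CH2 side, leaving the bromine syn to the ring CH=, but the preference is a prediction and the ratio can be tuned through the phosphine. The sequence comes back to the route at 15.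

Further compounds
F1 | step 3 | (5R)-5-bromo-6-chloro-6-methylhept-1-ene | C=CCC[C@@H](Br)C(C)(C)Cl
F2 | step 3 | (4R)-4-bromo-5-chloro-5-methylhexanal | O=CCC[C@@H](Br)C(C)(C)Cl
F3 | step 5 | methyl (6R)-6-bromo-7-chloro-7-methyl-3-oxo-2-(3-oxobutyl)octanoate | COC(=O)C(CCC(C)=O)C(=O)CC[C@@H](Br)C(C)(C)Cl
F4 | step 9 | (4R,6R)-4-bromo-9-(dibromomethylidene)-5,5-dimethylspiro[5.5]undec-7-en-1-one | O=C1CC[C@@H](Br)C(C)(C)[C@@]12C=CC(=C(Br)Br)CC2
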